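The next flask could carry 2.1 mol% of catalyst instead of 0.53 mol%, or stand longer, and either change is worth making only if it buys target.

starting material 2.0 M; catalyst 0.53 mol%; time 15 d

    crystals ⇌ target, rate k1*(cs1 - [target]) while solid is left; crystals form when [target] > cs1 (cs1 = 26 mM, k1 = 2.2 min⁻¹)
    catalyst + other conformer → catalyst + isomer of the product (k2 = 2.2 M⁻¹ min⁻¹)
    starting material + catalyst → catalyst + target (k3 = 1.8 M⁻¹ min⁻¹)
    starting material ⇌ other conformer, settled at all times (K4 = 1.1)

- amounts and yields of target count crystals too
- given per volume of solution although it is solid: crystals
- in a conversion other conformer counts as not yet reacted
- run time (flask): 15 d

1. how much target there is at 15 d, in percent of the starting material charged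
2. amount of target if the flask were left three thousand times as long, in percent of the starting material charged

The reckoning joins the two ends of the run. During the run, the other conformer stays at 1.1 times [starting material]. Target therefore forms at 1.8 M⁻¹ min⁻¹ times [catalyst][starting material], and isomer of the product at 2.42 M⁻¹ min⁻¹ times the same product of concentrations. The catalyst is given back in both steps and cancels from their ratio, so each portion of material leaving the pool of starting material and other conformer becomes target with the branching share 42.7 %, the selectivity of Curtin–Hammett conditions.

At the far end, the 10.6 mM of catalyst makes the pool decay pseudo-first-order at 0.0213 min⁻¹, a half-life of 0.542 h. The 15 d allowed is about 664 such half-lives, so the pool should be consumed and the target should equal the share. Target beyond 26 mM crystallises, but crystals count as target. Neither catalyst loading nor time appears in the share, so this reckoning keeps the recipe.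

The forecast gives 42.65 % (from 42.2 % to 43.1 %) at the asked time and 42.65 % for the long wait, holding that “waiting longer adds nothing because neither product reacts further”.

The simulated flask gives 42.7 % at the asked time and 42.7 % for the long wait, and it reaches half of its conversion at 0.542 h. Ten times the time leaves target at 42.7 %. The loss to isomer of the product, 57.3 % by the share, comes from the balance of starting material with other conformer: the run without that equilibrium gives 100 % of target against 42.7 %.

For the neighbour flask with 2.1 mol% of catalyst, the share remains 42.7 %, while the reckoned half-life of the pool shortens to 0.137 h. That flask gives 42.7 %.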